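**Retrosynthetic overview**
- The acetic acid arm at C3 is added last, by axial C–C bond formation on the peroxycarbenium ion of a 3‑methoxy‑1,2‑dioxane.
- The 1,2‑dioxane (the only ring, formed in step 7) comes from 6‑endo cycloperoxymercuration of a C3 hydroperoxy acetal onto a (Z)‑C5=C6 olefin; C4 relays its configuration to C6.
- C3–C6 and the (Z)‑olefin come from furan: lithiation, ethylcuprate formation, dearomatising 1,2‑metallate ring opening and iodination (key step). C4 is set by RAMP‑hydrazone ethylation.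
- The side chain C7–C14 comes from hex‑1‑ene by two Zr‑catalysed carboaluminations and is joined at C6–C7 by Negishi coupling.

Assumption: (+)‑(NMI)2ZrCl2 and RAMP are taken as the reagent antipodes that give the (S) centres drawn; if the sense is the opposite, the mirror‑image reagent is used.

**Step 1**
Reactants: 1 hex‑1‑ene
Product: 3 (S)‑4‑methyloct‑1‑ene, via (S)‑dimethyl(2‑methylhexyl)alane 2 (not isolated)
Conditions: Me3Al, (+)‑(NMI)2ZrCl2 (3 mol %), MAO, CH2Cl2, 0→23 °C; then Zn(OTf)2, DMF, Pd(DPEphos)Cl2/DIBAL (cat.), bromoethene, 70 °C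
Reagents that add atoms: trimethylaluminium C[Al](C)C; bromoethene C=CBr
Why: Zr‑catalysed asymmetric carboalumination (ZACA) adds Me/Al across the terminal olefin under catalyst control (sets the future C10) and the alkylalane is vinylated in the same pot by Pd/Zn cross‑coupling.

**Step 2**
Reactants: 3 (S)‑4‑methyloct‑1‑ene
Product: 5 (2S,4S)‑2‑ethyl‑1‑iodo‑4‑methyloctane, via diethyl[(2S,4S)‑2‑ethyl‑4‑methyloctyl]alane 4 (not isolated)
Conditions: Et3Al, (+)‑(NMI)2ZrCl2 (5 mol %), IBAO, CH2Cl2, 0 °C; then I2, THF, 0 °C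
Reagents that add atoms: triethylaluminium CC[Al](CC)CC; iodine II
Why: a second ZACA reaction (ethylalumination) sets the future C8 by catalyst control, and iodinolysis of the C–Al bond gives the primary iodide.

**Step 3**
Reactants: 6 furan; 7 RAMP, (R)‑1‑amino‑2‑(methoxymethyl)pyrrolidine
Product: 14 (R,E)‑N‑[(Z)‑4‑iodohex‑3‑enylidene]‑2‑(methoxymethyl)pyrrolidin‑1‑amine, via furan‑2‑yllithium 8 (not isolated), via lithium ethyl(furan‑2‑yl)cuprate 9 (not isolated), via ring‑opened copper dienolate 10 (not isolated), via copper silyl dienol ether 11 (not isolated), via iodo silyl dienol ether 12 (not isolated), via (Z)‑4‑iodohex‑3‑enal 13 (not isolated)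
Conditions: n‑BuLi, THF, 0 °C; EtMgBr/CuBr·SMe2, Et2O–Me2S, −40→20 °C; TMSCl, −78 °C; I2, −78 °C; pH 7 buffer; then 7, Et2O, MgSO4, 0 °C
Reagents that add atoms: ethylmagnesium bromide CC[Mg]Br; iodine II
Why: Proposed new method: in cuprate 9 the furyl C2 is a carbenoid with C–O as leaving group, so ethyl migrates from Cu to C2 with inversion and C–O cleavage (1,2‑metallate rearrangement), trading furan aromaticity for a lithium dienolate and leaving Cu cis to the ring‑derived chain, so that iodine (later C7) is cis to C4 and ethyl trans, i.e. the (Z)‑olefin; the closest known reactions are the copper‑mediated 1,2‑metallate ring opening of 5‑lithio‑2,3‑dihydrofurans and the ring‑opening 1,2‑migrations of 2‑furyl‑ and 2‑benzofurylborates; silylation protects the enolate from iodine and the labile aldehyde is stored as its hydrazone.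

**Step 4**
Reactants: 5 (2S,4S)‑2‑ethyl‑1‑iodo‑4‑methyloctane; 14 iodo‑alkenyl RAMP hydrazone
Product: 16 (R,E)‑N‑[(3Z,6S,8S)‑4,6‑diethyl‑8‑methyldodec‑3‑enylidene]‑2‑(methoxymethyl)pyrrolidin‑1‑amine, via [(2S,4S)‑2‑ethyl‑4‑methyloctyl]zinc iodide 15 (not isolated)
Conditions: 5, Zn dust, LiCl, THF, 50 °C; then 14, Pd(dppf)Cl2 (5 mol %), THF/NMP, 50 °C
Reagents that add atoms: none
Why: Negishi sp2–sp3 coupling of the alkenyl iodide with the primary alkylzinc proceeds with retention of olefin geometry, so C7 ends cis to C4.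

**Step 5**
Reactants: 16 RAMP hydrazone of (3Z,6S,8S)‑4,6‑diethyl‑8‑methyldodec‑3‑enal
Product: 18 (R,E)‑N‑[(2S,3Z,6S,8S)‑2,4,6‑triethyl‑8‑methyldodec‑3‑enylidene]‑2‑(methoxymethyl)pyrrolidin‑1‑amine, via lithium azaenolate 17 (not isolated)
Conditions: LDA, THF, 0 °C; EtI, −100→−78 °C
Reagents that add atoms: iodoethane CCI
Why: Enders hydrazone alkylation: the chelated lithium azaenolate is ethylated at the α‑carbon on the face away from the methoxymethyl arm, which sets C4 as (S) without moving the (Z)‑olefin.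

**Step 6**
Reactants: 18 ethylated RAMP hydrazone
Product: 19 (2S,3Z,6S,8S)‑2,4,6‑triethyl‑8‑methyldodec‑3‑enal
Conditions: sat. aq. oxalic acid, Et2O, 0→20 °C (two‑phase)
Reagents that add atoms: water O
Why: mild two‑phase acid hydrolysis of the hydrazone frees the aldehyde without epimerising the α‑centre and returns the auxiliary.

**Step 7**
Reactants: 19 (2S,3Z,6S,8S)‑2,4,6‑triethyl‑8‑methyldodec‑3‑enal
Product: 23 (4S,6S)‑4,6‑diethyl‑6‑[(2S,4S)‑2‑ethyl‑4‑methyloctyl]‑3‑methoxy‑1,2‑dioxane (both C3 epimers), via dimethyl acetal 20 (not isolated), via hydroperoxy acetal 21 (not isolated), via organomercurial 22 (not isolated)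
Conditions: HC(OMe)3, MeOH, PPTS, 20 °C; H2O2 (ethereal), CSA (cat.), 0 °C; Hg(OAc)2, CH2Cl2, 0 °C; NaBH4, 3 M NaOH, 0 °C
Reagents that add atoms: trimethyl orthoformate COC(OC)OC; hydrogen peroxide OO
Why: acetal perhydrolysis followed by cycloperoxymercuration–demercuration: the OOH adds 6‑endo (Markovnikov, tertiary C6) and anti to Hg through a chair in which C4–H lies in the olefin plane (A1,3 strain with the cis C7), so the ethyl that was trans to C4 becomes equatorial and cis to the C4 ethyl and the side chain axial, which sets C6; NaBH4 then replaces Hg by H.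

**Step 8**
Reactants: 23 3‑methoxy‑1,2‑dioxane
Product: 26 2‑[(3S,4S,6S)‑4,6‑diethyl‑6‑[(2S,4S)‑2‑ethyl‑4‑methyloctyl]‑1,2‑dioxan‑3‑yl]acetic acid, via peroxycarbenium triflate 24 (not isolated), via trimethylsilyl ester 25 (not isolated)
Conditions: CH2=C(OTMS)2 (3 equiv), TMSOTf (0.3 equiv), CH2Cl2, −78 °C; aq. citric acid work‑up
Reagents that add atoms: 1,1‑bis(trimethylsilyloxy)ethene C=C(O[Si](C)(C)C)O[Si](C)(C)C
Why: Lewis‑acid ionisation gives the six‑membered peroxycarbenium ion and Mukaiyama‑type addition of the ketene bis‑silyl acetal along the axial trajectory (trans to the axial C6 chain, cis to the equatorial C4 ethyl) sets C3; the silyl ester falls to the free acid on work‑up, so the base‑sensitive secondary peroxide never meets hydroxide.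

**Compound list**
1 | hex‑1‑ene | C=CCCCC | starting material
2 | (S)‑dimethyl(2‑methylhexyl)alane | CCCC[C@H](C)C[Al](C)C | intermediate
3 | (S)‑4‑methyloct‑1‑ene | CCCC[C@H](C)CC=C | intermediate
4 | diethyl[(2S,4S)‑2‑ethyl‑4‑methyloctyl]alane | CCCC[C@H](C)C[C@H](CC)C[Al](CC)CC | intermediate
5 | (2S,4S)‑2‑ethyl‑1‑iodo‑4‑methyloctane | CCCC[C@H](C)C[C@H](CC)CI | intermediate
6 | furan | c1ccoc1 | starting material
7 | RAMP, (R)‑1‑amino‑2‑(methoxymethyl)pyrrolidine | COC[C@H]1CCCN1N | starting material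
8 | furan‑2‑yllithium | [Li]c1ccco1 | intermediate
9 | lithium ethyl(furan‑2‑yl)cuprate | [Li+].CC[Cu-]c1ccco1 | intermediate
10 | lithium (1Z,3Z)‑4‑cupriohexa‑1,3‑dien‑1‑olate | [Li+].CC/C([Cu])=C/C=C\[O-] | intermediate
11 | (1Z,3Z)‑4‑cuprio‑1‑(trimethylsilyloxy)hexa‑1,3‑diene | CC/C([Cu])=C/C=C\O[Si](C)(C)C | intermediate
12 | (1Z,3Z)‑4‑iodo‑1‑(trimethylsilyloxy)hexa‑1,3‑diene | CC/C(I)=C/C=C\O[Si](C)(C)C | intermediate
13 | (Z)‑4‑iodohex‑3‑enal | CC/C(I)=C/CC=O | intermediate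
14 | (R,E)‑N‑[(Z)‑4‑iodohex‑3‑enylidene]‑2‑(methoxymethyl)pyrrolidin‑1‑amine | COC[C@H]1CCCN1/N=C/C/C=C(/CC)I | intermediate
15 | [(2S,4S)‑2‑ethyl‑4‑methyloctyl]zinc iodide | CCCC[C@H](C)C[C@H](CC)C[Zn]I | intermediate
16 | (R,E)‑N‑[(3Z,6S,8S)‑4,6‑diethyl‑8‑methyldodec‑3‑enylidene]‑2‑(methoxymethyl)pyrrolidin‑1‑amine | COC[C@H]1CCCN1/N=C/C/C=C(/CC)C[C@@H](CC)C[C@@H](C)CCCC | intermediate
17 | lithium azaenolate of 16 (α‑deprotonated at C2 of the dodecenylidene chain) | [Li+].COC[C@H]1CCCN1[N-]C=C/C=C(/CC)C[C@@H](CC)C[C@@H](C)CCCC | intermediate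
18 | (R,E)‑N‑[(2S,3Z,6S,8S)‑2,4,6‑triethyl‑8‑methyldodec‑3‑enylidene]‑2‑(methoxymethyl)pyrrolidin‑1‑amine | COC[C@H]1CCCN1/N=C/[C@@H](CC)/C=C(/CC)C[C@@H](CC)C[C@@H](C)CCCC | intermediate
19 | (2S,3Z,6S,8S)‑2,4,6‑triethyl‑8‑methyldodec‑3‑enal | O=C[C@@H](CC)/C=C(/CC)C[C@@H](CC)C[C@@H](C)CCCC | intermediate
20 | (2S,3Z,6S,8S)‑2,4,6‑triethyl‑1,1‑dimethoxy‑8‑methyldodec‑3‑ene | COC(OC)[C@@H](CC)/C=C(/CC)C[C@@H](CC)C[C@@H](C)CCCC | intermediate
21 | (2S,3Z,6S,8S)‑2,4,6‑triethyl‑1‑hydroperoxy‑1‑methoxy‑8‑methyldodec‑3‑ene (both C1 epimers) | COC(OO)[C@@H](CC)/C=C(/CC)C[C@@H](CC)C[C@@H](C)CCCC | intermediate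
22 | 5‑(acetoxymercurio) derivative of 23 (Hg anti to the new C6–O bond) | CCCC[C@H](C)C[C@H](CC)C[C@@]1(CC)C([Hg]OC(C)=O)[C@H](CC)C(OC)OO1 | intermediate
23 | (4S,6S)‑4,6‑diethyl‑6‑[(2S,4S)‑2‑ethyl‑4‑methyloctyl]‑3‑methoxy‑1,2‑dioxane (both C3 epimers) | CCCC[C@H](C)C[C@H](CC)C[C@@]1(CC)C[C@H](CC)C(OC)OO1 | intermediate
24 | (4S,6S)‑4,6‑diethyl‑6‑[(2S,4S)‑2‑ethyl‑4‑methyloctyl]‑5,6‑dihydro‑4H‑1,2‑dioxin‑2‑ium triflate | CCCC[C@H](C)C[C@H](CC)C[C@@]1(CC)C[C@H](CC)C=[O+]O1.[O-]S(=O)(=O)C(F)(F)F | intermediate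
25 | trimethylsilyl 2‑[(3S,4S,6S)‑4,6‑diethyl‑6‑[(2S,4S)‑2‑ethyl‑4‑methyloctyl]‑1,2‑dioxan‑3‑yl]acetate | CCCC[C@H](C)C[C@H](CC)C[C@@]1(CC)C[C@H](CC)[C@H](CC(=O)O[Si](C)(C)C)OO1 | intermediate
26 | 2‑[(3S,4S,6S)‑4,6‑diethyl‑6‑[(2S,4S)‑2‑ethyl‑4‑methyloctyl]‑1,2‑dioxan‑3‑yl]acetic acid | CCCC[C@H](C)C[C@H](CC)C[C@@]1(CC)C[C@H](CC)[C@H](CC(=O)O)OO1 | target

**Step count**
Total steps: 8. Longest linear sequence: 7 (steps 1, 2, 4, 5, 6, 7, 8).

**Steps most likely to fail, with fallbacks**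

Step 3. The furylcuprate may not rearrange, or the dienolate may be iodinated. The fallback sets out from iodide 5 and returns at hydrazone 16, replacing steps 3 and 4. Iodide 5 is turned into the Grignard reagent [(2S,4S)‑2‑ethyl‑4‑methyloctyl]magnesium iodide F1 and, with CuBr·SMe2, into the organocopper reagent [(2S,4S)‑2‑ethyl‑4‑methyloctyl]copper F2. Syn‑carbocupration of but‑1‑yne (Normant) gives the alkenylcopper [(1Z,4S,6S)‑2,4‑diethyl‑6‑methyldec‑1‑enyl]copper F3, with copper cis to the new chain. Opening of oxirane gives the homoallylic alcohol (3Z,6S,8S)‑4,6‑diethyl‑8‑methyldodec‑3‑en‑1‑ol F4. Dess–Martin oxidation gives the aldehyde (3Z,6S,8S)‑4,6‑diethyl‑8‑methyldodec‑3‑enal F5, which is condensed with 7 to give 16.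

Step 7. Regiochemistry, the A1,3‑controlled facial course, or epoxide formation on demercuration may fail. The fallback sets out from aldehyde 19 and returns at 23. The dimethyl acetal 20 is isolated and its C5=C6 olefin is hydroperoxysilylated (Co(thd)2, O2, Et3SiH; Mukaiyama–Isayama) to the tertiary silyl peroxide (2S,6S,8S)‑2,4,6‑triethyl‑1,1‑dimethoxy‑8‑methyl‑4‑(triethylsilylperoxy)dodecane F6, as both C4 epimers. TsOH in MeOH then closes the ring by transperoxyacetalisation to 23 together with its 6‑epimer, (4S,6R)‑4,6‑diethyl‑6‑[(2S,4S)‑2‑ethyl‑4‑methyloctyl]‑3‑methoxy‑1,2‑dioxane F7, which is removed by chromatography. Mercury is avoided but C6 control is given up.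

Step 8. The facial selectivity at C3 next to the C4 ethyl may be poor or reversed. The fallback sets out from aldehyde 19 and returns at 26, introducing hydride last instead of carbon.
- Roskamp homologation (tert‑butyl diazoacetate, SnCl2) gives the β‑keto ester tert‑butyl (4S,5Z,8S,10S)‑4,6,8‑triethyl‑10‑methyl‑3‑oxotetradec‑5‑enoate F8, used at once because C4 is now epimerisable.
- H2O2/MeOH/CSA gives the hydroperoxy ketal tert‑butyl (4S,5Z,8S,10S)‑4,6,8‑triethyl‑3‑hydroperoxy‑3‑methoxy‑10‑methyltetradec‑5‑enoate F9.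
- Peroxymercuration as in step 7 gives the organomercurial F10 and, after NaBH4, tert‑butyl 2‑[(4S,6S)‑4,6‑diethyl‑6‑[(2S,4S)‑2‑ethyl‑4‑methyloctyl]‑3‑methoxy‑1,2‑dioxan‑3‑yl]acetate F11.
- Ionic hydrogenation (Et3SiH, TMSOTf) gives tert‑butyl 2‑[(3S,4S,6S)‑4,6‑diethyl‑6‑[(2S,4S)‑2‑ethyl‑4‑methyloctyl]‑1,2‑dioxan‑3‑yl]acetate F12, and TFA gives 26.
- Hydride now takes the face that the carbon nucleophile took in step 8, so this is the remedy if step 8 gives mainly the 3‑epimer.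

**Further compounds**
F1 | step 3 | [(2S,4S)‑2‑ethyl‑4‑methyloctyl]magnesium iodide | CCCC[C@H](C)C[C@H](CC)C[Mg]I
F2 | step 3 | [(2S,4S)‑2‑ethyl‑4‑methyloctyl]copper | CCCC[C@H](C)C[C@H](CC)C[Cu]
F3 | step 3 | [(1Z,4S,6S)‑2,4‑diethyl‑6‑methyldec‑1‑enyl]copper | CC/C(=C/[Cu])C[C@@H](CC)C[C@@H](C)CCCC
F4 | step 3 | (3Z,6S,8S)‑4,6‑diethyl‑8‑methyldodec‑3‑en‑1‑ol | OCC/C=C(/CC)C[C@@H](CC)C[C@@H](C)CCCC
F5 | step 3 | (3Z,6S,8S)‑4,6‑diethyl‑8‑methyldodec‑3‑enal | O=CC/C=C(/CC)C[C@@H](CC)C[C@@H](C)CCCC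
F6 | step 7 | (2S,6S,8S)‑2,4,6‑triethyl‑1,1‑dimethoxy‑8‑methyl‑4‑(triethylsilylperoxy)dodecane (both C4 epimers) | COC(OC)[C@@H](CC)CC(CC)(OO[Si](CC)(CC)CC)C[C@@H](CC)C[C@@H](C)CCCC
F7 | step 7 | (4S,6R)‑4,6‑diethyl‑6‑[(2S,4S)‑2‑ethyl‑4‑methyloctyl]‑3‑methoxy‑1,2‑dioxane | CCCC[C@H](C)C[C@H](CC)C[C@]1(CC)C[C@H](CC)C(OC)OO1
F8 | step 8 | tert‑butyl (4S,5Z,8S,10S)‑4,6,8‑triethyl‑10‑methyl‑3‑oxotetradec‑5‑enoate | CC(C)(C)OC(=O)CC(=O)[C@@H](CC)/C=C(/CC)C[C@@H](CC)C[C@@H](C)CCCC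
F9 | step 8 | tert‑butyl (4S,5Z,8S,10S)‑4,6,8‑triethyl‑3‑hydroperoxy‑3‑methoxy‑10‑methyltetradec‑5‑enoate | CC(C)(C)OC(=O)CC(OC)(OO)[C@@H](CC)/C=C(/CC)C[C@@H](CC)C[C@@H](C)CCCC
F10 | step 8 | 5‑(acetoxymercurio) derivative of F11 | CCCC[C@H](C)C[C@H](CC)C[C@@]1(CC)C([Hg]OC(C)=O)[C@H](CC)C(OC)(CC(=O)OC(C)(C)C)OO1
F11 | step 8 | tert‑butyl 2‑[(4S,6S)‑4,6‑diethyl‑6‑[(2S,4S)‑2‑ethyl‑4‑methyloctyl]‑3‑methoxy‑1,2‑dioxan‑3‑yl]acetate | CCCC[C@H](C)C[C@H](CC)C[C@@]1(CC)C[C@H](CC)C(OC)(CC(=O)OC(C)(C)C)OO1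
F12 | step 8 | tert‑butyl 2‑[(3S,4S,6S)‑4,6‑diethyl‑6‑[(2S,4S)‑2‑ethyl‑4‑methyloctyl]‑1,2‑dioxan‑3‑yl]acetate | CCCC[C@H](C)C[C@H](CC)C[C@@]1(CC)C[C@H](CC)[C@H](CC(=O)OC(C)(C)C)OO1
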